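Readings and results are calculated for an exercise; scatter was added.

A flask in which every unit of free monomer ends in chains cannot be what the earlier runs show: in larch the free monomer reads 0% at 4.00 d with 57% in chains, and in birch it reads 0% at 8.00 h with 41% in chains.

the same everywhere: free monomer 0.40 M
- larch: initiator 1.3 mM; temperature −8 °C; run made earlier
- birch: initiator 3 mM; temperature 20 °C; run made earlier
- gamma: initiator 2.0 mM; temperature 5 °C; time 4.0 d
- alpha: initiator 2.0 mM; temperature −20 °C; time 4.0 d
- delta: initiator 2.0 mM; temperature 30 °C; time 4.0 d

larch run (percent of the free monomer charged)

| time / d | monomer in chains / % | free monomer / % |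
|---|---|---|
| 1.04 | 47 | 22 |
| 2.08 | 55 | 4 |
| 2.50 | 56 | 3 |
| 4.00 | 57 | 0 |
| 5.00 | 57 | 1 |

birch run (percent of the free monomer charged)

| time / h | monomer in chains / % | free monomer / % |
|---|---|---|
| 2.50 | 38 | 8 |
| 4.00 | 40 | 1 |
| 8.00 | 41 | 0 |
| 15.0 | 39 | 3 |
| 30.0 | 39 | 2 |

(scatter of a reading: 1.5 percentage points)

- which flask leads in amount of monomer in chains, in percent of the free monomer charged ("all alike" within 1.5 percentage points) (gamma / alpha / delta / all alike)
- how much monomer in chains is there at the end, in percent of the free monomer charged: gamma
- how much monomer in chains is there at the end, in percent of the free monomer charged: alpha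
- how much monomer in chains is there at the end, in percent of the free monomer charged: delta

So to the main step, free monomer into chains, I add one more process, a loss, and I reckon with what is not kept. The late readings average 57.0% in larch and 39.7% in birch. I assume that keeping goes with [initiator] and losing with [free monomer], which these runs cannot test, since they share one monomer charge and differ in both initiator and temperature. My loss number is therefore the lost-to-kept ratio at the end times the charged [initiator]/[free monomer]. It reads 0.00245 in larch and 0.0114 in birch. Letting it grow by a steady factor per degree, I get for gamma's temperature the loss number 0.00501, so I reckon that gamma keeps a share of 50.0%. The same reckoning gives delta 20.2% and alpha a share of 79.8%.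

Then comes the clock, which I follow through the fraction left. I take free monomer to fall exponentially at a rate proportional to [initiator], and I carry the first readings of both runs across the degrees in the same way. By this estimate 2.15% stays free in alpha, so I commit to 78.1% there and name alpha as the flask that leads.

The forecast names alpha too, with 49% for gamma, 57% for alpha and 35% for delta, on the ground that “Chains keep a constant share of the monomer consumed”. It stands near my gamma but differs from my alpha and delta.

The flasks end at 47.5% in gamma, 75.8% in alpha and 26.8% in delta, so alpha leads, and alpha still holds 4.3% of its free monomer at 4.00 d. Gamma's result, put back into the loss number, reads 0.00553 beside my 0.00501.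

    initiator ⇌ dormant form (K = 8.40, k = 0.500 h⁻¹, Ea = 84.0 kJ mol⁻¹, ΔH = −52.0 kJ mol⁻¹)
    free monomer + initiator → living end + monomer in chains (k = 2.10 M⁻¹ h⁻¹, Ea = 56.0 kJ mol⁻¹)
    free monomer + living end → monomer in chains + living end, rate k3*[living end]*[free monomer] (k = 150 M⁻¹ h⁻¹, Ea = 47.0 kJ mol⁻¹)
    free monomer + monomer in chains → side product (k = 0.610 M⁻¹ h⁻¹, Ea = 78.0 kJ mol⁻¹)
    (constants at 5 °C)

In the neighbour of gamma charged with 0.24 M of free monomer, that loss number gives a lost-to-kept ratio of 0.663, hence 60.1% in chains. The computed flask gives 54.8%, with 0.00111 M of living end against 0.00133 M in gamma.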